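**Plan**

- Retrosynthesis: the eight aryl C–Br bonds, the four phenol O–H bonds (carried as OMe) and the pyrrole N–H bond (carried as N-tosyl) are unmasked last.
- Feature used: pyrrole C2 and C5 are each joined to a benzene ring through a single ketone carbon. Each C=O carbon can therefore be CO placed between a pyrrole C–Br bond and an arylboron reagent, and the cut falls on both sides of each carbonyl (C2–CO, C5–CO and two CO–aryl bonds).
- This leads to a 2,5-dibromo-3,4-diaryl-N-tosylpyrrole, cut further at its two C–Br bonds, at C3–C4 (reductive carbonyl coupling) and at the two N–CH2 bonds, back to tosylamide and a phenacyl bromide.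
- Forward: N-alkylation joins the two phenacyl units; McMurry coupling closes the only ring built in the route (the pyrrole, at C3–C4) and DDQ aromatises it; NBS brominates C2 and C5; the twofold carbonylative coupling attaches both aroyl groups; N–S cleavage, O-demethylation and eightfold bromination finish.
- Stereochemistry: the target has no stereocentre and none is created.

Key step: step 5

Remark: in steps 1, 4, 7 and 8 and in the twofold aroylation of the first fallback, the partly alkylated, brominated, demethylated or aroylated species are driven on by excess reagent and are not listed separately; the monoketone of step 5 is numbered because its remaining C–Br bond must react under changed electronics; step 5 takes up two molecules each of 7 and 8 per molecule of 6, and since CO is dosed by pressure and not by equivalents, the second molecule of each is entered on the reagent line of that step.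

**Route**

Step 1
Reactants: 1 4-methylbenzenesulfonamide; 2 2-bromo-1-(4-methoxyphenyl)ethanone (2.1 equiv)
Product: 3 N,N-bis[2-(4-methoxyphenyl)-2-oxoethyl]-4-methylbenzenesulfonamide
Conditions: K2CO3, acetone, reflux
Reagents that add atoms: none
Why: The sulfonamide is acidic enough for K2CO3 and its anion displaces bromide from the reactive α-bromo ketone twice (twofold SN2 N-alkylation), the second alkylation being the last one possible.

Step 2
Reactants: 3 N,N-bis[2-(4-methoxyphenyl)-2-oxoethyl]-4-methylbenzenesulfonamide
Product: 4 3,4-bis(4-methoxyphenyl)-1-(4-methylbenzenesulfonyl)-2,5-dihydro-1H-pyrrole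
Conditions: TiCl4, Zn, pyridine, THF, 0 °C then reflux
Reagents that add atoms: none
Why: Intramolecular McMurry coupling, in which low-valent titanium from TiCl4 and Zn joins the two aryl ketones to a five-membered titanium pinacolate that is deoxygenated at reflux to the doubly aryl-conjugated alkene, as is established for diaryl ketones and for 1,5-diketones with a heteroatom in the tether.

Step 3
Reactants: 4 3,4-bis(4-methoxyphenyl)-1-(4-methylbenzenesulfonyl)-2,5-dihydro-1H-pyrrole
Product: 5 3,4-bis(4-methoxyphenyl)-1-(4-methylbenzenesulfonyl)-1H-pyrrole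
Conditions: DDQ, 1,4-dioxane, 80 °C
Reagents that add atoms: none
Why: DDQ dehydrogenation of a 3-pyrroline, in which hydride abstraction from an allylic N–CH2 position gives a cation stabilised by nitrogen and the 4-methoxyphenyl-substituted alkene, and proton loss from the other CH2 group aromatises the ring.

Step 4
Reactants: 5 3,4-bis(4-methoxyphenyl)-1-(4-methylbenzenesulfonyl)-1H-pyrrole
Product: 6 2,5-dibromo-3,4-bis(4-methoxyphenyl)-1-(4-methylbenzenesulfonyl)-1H-pyrrole
Conditions: NBS (2.1 equiv), DMF, 0 °C to rt
Reagents that add atoms: N-bromosuccinimide, O=C1CCC(=O)N1Br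
Why: Electrophilic aromatic bromination, in which attack at the two free α-positions gives a cation stabilised by the adjacent 4-methoxyphenyl group and by nitrogen, so these positions should react ahead of the anisyl carbons ortho to methoxy.

Step 5
Reactants: 6 2,5-dibromo-3,4-bis(4-methoxyphenyl)-1-(4-methylbenzenesulfonyl)-1H-pyrrole; 7 4-methoxyphenylboronic acid (3 equiv); 8 carbon monoxide
Product: 10 [3,4-bis(4-methoxyphenyl)-1-(4-methylbenzenesulfonyl)-1H-pyrrole-2,5-diyl]bis[(4-methoxyphenyl)methanone], via monoketone monobromide 9 (not isolated)
Conditions: Pd(OAc)2 (5 mol %), di(1-adamantyl)-n-butylphosphine (15 mol %), TMEDA (3 equiv), CO (5 bar), toluene, 100 °C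
Reagents that add atoms: 4-methoxyphenylboronic acid (second molecule), COc1ccc(B(O)O)cc1; carbon monoxide (second molecule), [C-]#[O+]
Why: Zerovalent palladium, formed from Pd(OAc)2 and the bulky electron-rich dialkylphosphine, inserts into one C–Br bond of 6, the π-excessive pyrrol-2-yl group migrates to coordinated CO to give an acylpalladium bromide, and aryl transfer from 7 followed by reductive elimination releases monoketone 9; the same cycle at the second C–Br bond consumes a second molecule each of 7 and 8 and gives 10, so that one molecule of 6, two of 7 and two of 8 make up the product. The closest known reaction is the carbonylative Suzuki–Miyaura coupling of aryl and heteroaryl bromides to diaryl ketones, of which twofold versions on dihaloarenes are also known. No ring is closed and no stereocentre is formed; four C–C bonds (two pyrrole–CO and two CO–aryl) are made. The selectivity needed is CO insertion ahead of direct biaryl coupling at both sites: each pyrrolyl–palladium bond lies between the N-sulfonyl group and a neighbouring aryl ring, which slows transmetalation at that crowded centre, whereas insertion moves the metal one atom outwards and is kept fast by 5 bar of CO. The N-sulfonyl group, and in 9 the first aroyl group as well, keeps the C–Br bonds electron-poor enough for oxidative addition under CO, and the amine base avoids hydroxide or alkoxide that would strip the sulfonyl group prematurely.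

Step 6
Reactants: 10 [3,4-bis(4-methoxyphenyl)-1-(4-methylbenzenesulfonyl)-1H-pyrrole-2,5-diyl]bis[(4-methoxyphenyl)methanone]
Product: 11 [3,4-bis(4-methoxyphenyl)-1H-pyrrole-2,5-diyl]bis[(4-methoxyphenyl)methanone]
Conditions: NaOH, THF/H2O, 50 °C; then dilute HCl
Reagents that add atoms: none
Why: Nucleophilic N–S cleavage, in which hydroxide attacks sulfur and expels a pyrrolide made an unusually good leaving group by its two α-aroyl substituents, while the diaryl ketones have no α-hydrogen and are untouched; any material that lost the sulfonyl group in step 5 converges on 11 here.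

Step 7
Reactants: 11 [3,4-bis(4-methoxyphenyl)-1H-pyrrole-2,5-diyl]bis[(4-methoxyphenyl)methanone]
Product: 12 [3,4-bis(4-hydroxyphenyl)-1H-pyrrole-2,5-diyl]bis[(4-hydroxyphenyl)methanone]
Conditions: BBr3 (excess), CH2Cl2, −78 °C to rt; then H2O
Reagents that add atoms: none
Why: BBr3 ether cleavage, in which boron coordinates each methoxy oxygen and bromide removes the methyl group by SN2; this is standard for aryl methyl ethers and tolerated by diaryl ketones and the pyrrole N–H when excess reagent covers the Lewis-basic sites.

Step 8
Reactants: 12 [3,4-bis(4-hydroxyphenyl)-1H-pyrrole-2,5-diyl]bis[(4-hydroxyphenyl)methanone]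
Product: 13 [3,4-bis(3,5-dibromo-4-hydroxyphenyl)-1H-pyrrole-2,5-diyl]bis[(3,5-dibromo-4-hydroxyphenyl)methanone]
Conditions: Br2 (8.4 equiv), AcOH, rt; then aq. NaHSO3
Reagents that add atoms: bromine, BrBr
Why: Electrophilic aromatic bromination, in which each phenol has its para position blocked and both ortho positions free, so the eight ortho sites should be filled (as in the dibromination of 4-hydroxyaryl ketones) while the fully substituted, doubly acylated pyrrole ring offers no site.

**Compound list**

1 | 4-methylbenzenesulfonamide | Cc1ccc(cc1)S(N)(=O)=O | starting material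
2 | 2-bromo-1-(4-methoxyphenyl)ethanone | COc1ccc(cc1)C(=O)CBr | starting material
3 | N,N-bis[2-(4-methoxyphenyl)-2-oxoethyl]-4-methylbenzenesulfonamide | COc1ccc(cc1)C(=O)CN(CC(=O)c1ccc(OC)cc1)S(=O)(=O)c1ccc(C)cc1 | intermediate
4 | 3,4-bis(4-methoxyphenyl)-1-(4-methylbenzenesulfonyl)-2,5-dihydro-1H-pyrrole | COc1ccc(cc1)C1=C(c2ccc(OC)cc2)CN(C1)S(=O)(=O)c1ccc(C)cc1 | intermediate
5 | 3,4-bis(4-methoxyphenyl)-1-(4-methylbenzenesulfonyl)-1H-pyrrole | COc1ccc(cc1)-c1cn(cc1-c1ccc(OC)cc1)S(=O)(=O)c1ccc(C)cc1 | intermediate
6 | 2,5-dibromo-3,4-bis(4-methoxyphenyl)-1-(4-methylbenzenesulfonyl)-1H-pyrrole | COc1ccc(cc1)-c1c(Br)n(S(=O)(=O)c2ccc(C)cc2)c(Br)c1-c1ccc(OC)cc1 | intermediate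
7 | 4-methoxyphenylboronic acid | COc1ccc(B(O)O)cc1 | starting material
8 | carbon monoxide | [C-]#[O+] | starting material
9 | [5-bromo-3,4-bis(4-methoxyphenyl)-1-(4-methylbenzenesulfonyl)-1H-pyrrol-2-yl](4-methoxyphenyl)methanone | COc1ccc(cc1)C(=O)c1c(-c2ccc(OC)cc2)c(-c2ccc(OC)cc2)c(Br)n1S(=O)(=O)c1ccc(C)cc1 | intermediate (not isolated)
10 | [3,4-bis(4-methoxyphenyl)-1-(4-methylbenzenesulfonyl)-1H-pyrrole-2,5-diyl]bis[(4-methoxyphenyl)methanone] | COc1ccc(cc1)C(=O)c1c(-c2ccc(OC)cc2)c(-c2ccc(OC)cc2)c(C(=O)c2ccc(OC)cc2)n1S(=O)(=O)c1ccc(C)cc1 | intermediate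
11 | [3,4-bis(4-methoxyphenyl)-1H-pyrrole-2,5-diyl]bis[(4-methoxyphenyl)methanone] | COc1ccc(cc1)C(=O)c1[nH]c(C(=O)c2ccc(OC)cc2)c(-c2ccc(OC)cc2)c1-c1ccc(OC)cc1 | intermediate
12 | [3,4-bis(4-hydroxyphenyl)-1H-pyrrole-2,5-diyl]bis[(4-hydroxyphenyl)methanone] | Oc1ccc(cc1)C(=O)c1[nH]c(C(=O)c2ccc(O)cc2)c(-c2ccc(O)cc2)c1-c1ccc(O)cc1 | intermediate
13 | [3,4-bis(3,5-dibromo-4-hydroxyphenyl)-1H-pyrrole-2,5-diyl]bis[(3,5-dibromo-4-hydroxyphenyl)methanone] | O=C(c1cc(Br)c(O)c(Br)c1)c1[nH]c(C(=O)c2cc(Br)c(O)c(Br)c2)c(-c2cc(Br)c(O)c(Br)c2)c1-c1cc(Br)c(O)c(Br)c1 | target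

**Count**

Total steps: 8. Longest linear sequence: 8 steps (from 1 and 2; 7 and 8 are bought and enter at step 5).

**Steps most likely to fail**

Step 5. At the second C–Br bond the ring already carries one aroyl group, so migration of the now electron-poorer pyrrolyl group to CO slows and direct transmetalation can overtake it, placing an aryl instead of an aroyl group at one α-position. Early loss of the N-sulfonyl group would further slow oxidative addition. The fallback gives up the palladium chemistry and sets out from 5. NaOH in aqueous 1,4-dioxane at reflux (then dilute HCl) removes the sulfonyl group to give 3,4-bis(4-methoxyphenyl)-1H-pyrrole F1. Twofold Friedel–Crafts aroylation of F1 with 4-methoxybenzoyl chloride and AlCl3 in 1,2-dichloroethane (0 to 60 °C) would then give 11, since the two α-positions are the only free pyrrole carbons. The route is rejoined at 11, and steps 4 to 6 are not needed.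

Step 2. The coupling may stop at the titanium pinacolate, and forcing the deoxygenation at reflux invites reductive scission of the phenacyl C–N bonds. The fallback sets out from 3 and accepts the diol. TiCl4 and Zn in THF at −10 to 0 °C, with aqueous K2CO3 work-up, should give cis-3,4-bis(4-methoxyphenyl)-1-(4-methylbenzenesulfonyl)pyrrolidine-3,4-diol F2. Twofold acid-catalysed dehydration (catalytic 4-methylbenzenesulfonic acid, toluene, reflux, water separator) would lead directly to 5, so neither the high-temperature deoxygenation nor the DDQ step is needed. Either diol diastereomer would converge on 5, and the route is rejoined there.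

Step 4. Bromination may spill onto the anisyl rings ortho to methoxy, or stall after the first bromine because the sulfonyl group and that bromine deactivate the ring. The fallback sets out from 5 and introduces bromine by deprotonation instead of electrophilic substitution. Lithium diisopropylamide (THF, −78 °C) lithiates the α-position next to the sulfonylated nitrogen, and 1,2-dibromo-1,1,2,2-tetrachloroethane traps the anion to give 2-bromo-3,4-bis(4-methoxyphenyl)-1-(4-methylbenzenesulfonyl)-1H-pyrrole F3. A second lithiation at the remaining α-position and the same quench would give 6, where the route is rejoined.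

**Further compounds**

F1 | step 5 | 3,4-bis(4-methoxyphenyl)-1H-pyrrole | COc1ccc(cc1)-c1c[nH]cc1-c1ccc(OC)cc1
F2 | step 2 | (3R,4S)-3,4-bis(4-methoxyphenyl)-1-(4-methylbenzenesulfonyl)pyrrolidine-3,4-diol (cis, meso) | COc1ccc(cc1)[C@]1(O)CN(C[C@]1(O)c1ccc(OC)cc1)S(=O)(=O)c1ccc(C)cc1
F3 | step 4 | 2-bromo-3,4-bis(4-methoxyphenyl)-1-(4-methylbenzenesulfonyl)-1H-pyrrole | COc1ccc(cc1)-c1cn(S(=O)(=O)c2ccc(C)cc2)c(Br)c1-c1ccc(OC)cc1
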